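**Strategy.** Ring B (C5, C6, C7, C8, C9, C10) is disconnected at C9–C10 and C7–C8. Its C7=C8 olefin, flanked by the vicinal carbonyl carbons C12 on C8 and C11 on C9, is the retron of an acetylenedicarboxylate cycloaddition onto a ring A vinylcyclohexene. One thermal Diels–Alder reaction therefore closes ring B as the final ring, creates the quaternary C10 under control of the C1 oxygen stereocenter and brings in C11 and C12. Its precursor is (R)-2,4,4-trimethyl-3-vinylcyclohex-2-enyl pivalate. The adduct's 5,8-diene is then converted into the 5α-hydroxy-7-ene pattern by deconjugative protonation, α-face epoxidation and palladium-catalysed hydrogenolysis, followed by reduction, acylation and oxidation.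

Key step: step 5

Remark: positions are numbered as in drimanes (C1 carries the ester oxygen, C4 the gem-dimethyl group, C5 and C10 are the ring-fusion carbons, C11 sits on C9 and C12 on C8), β is the face of the C10 methyl group, and 3-ethoxy-2-methylcyclohex-2-en-1-one, dimethyl acetylenedicarboxylate and p-coumaric acid are taken as commercial.

**Step 1**
Reactants: 1 3-ethoxy-2-methylcyclohex-2-en-1-one
Product: 3 3-ethoxy-2,6,6-trimethylcyclohex-2-en-1-one, via 3-ethoxy-2,6-dimethylcyclohex-2-en-1-one 2 (not isolated)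
Conditions: LDA, THF, −78 °C, then MeI; recool, LDA, then MeI, −78 °C to rt
Reagents that add atoms: iodomethane CI
Why: Kinetic LDA deprotonation of a 3-alkoxyenone occurs at the α′ carbon C6 (Stork–Danheiser alkylation), so two successive enolate methylations should install the gem-dimethyl group that becomes C4 without leaving a stereocenter in the product.

**Step 2**
Reactants: 3 3-ethoxy-2,6,6-trimethylcyclohex-2-en-1-one
Product: 5 2,4,4-trimethyl-3-vinylcyclohex-2-en-1-one, via tertiary allylic alcohol 4 (not isolated)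
Conditions: CH2=CHMgBr, CeCl3, THF, −78 to 0 °C; then 1 M HCl, rt
Reagents that add atoms: vinylmagnesium bromide C=C[Mg]Br; water O
Why: Cerium-assisted 1,2-addition of the vinyl Grignard reagent to the hindered, non-enolisable ketone, followed by acid-mediated allylic transposition and enol ether hydrolysis (Stork–Danheiser enone transposition), should give the dienone, no stereocenter being formed.

**Step 3**
Reactants: 5 2,4,4-trimethyl-3-vinylcyclohex-2-en-1-one
Product: 6 (R)-2,4,4-trimethyl-3-vinylcyclohex-2-en-1-ol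
Conditions: (S)-2-methyl-CBS-oxazaborolidine (cat.), catecholborane, toluene, −78 °C
Reagents that add atoms: none
Why: Corey–Bakshi–Shibata reduction with the (S)-oxazaborolidine should deliver hydride to the ketone face defined by the large alkenyl flank and the small methylene flank, giving the (R)-allylic alcohol (the future C1 stereocenter) under catalyst control, while catecholborane at low temperature leaves the diene untouched.

**Step 4**
Reactants: 6 (R)-2,4,4-trimethyl-3-vinylcyclohex-2-en-1-ol
Product: 7 (R)-2,4,4-trimethyl-3-vinylcyclohex-2-en-1-yl pivalate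
Conditions: PivCl, pyridine, DMAP (cat.), CH2Cl2, 0 °C to rt
Reagents that add atoms: pivaloyl chloride CC(C)(C)C(Cl)=O
Why: DMAP-catalysed acylation of the secondary allylic alcohol proceeds with retention and provides a bulky, base-stable group that the later hydride reduction removes.

**Step 5**
Reactants: 7 (R)-2,4,4-trimethyl-3-vinylcyclohex-2-en-1-yl pivalate; 8 dimethyl acetylenedicarboxylate
Product: 9 dimethyl 1β-(pivaloyloxy)drima-5,8-diene-11,12-dioate
Conditions: toluene, 110 °C, sealed tube, BHT (cat.)
Reagents that add atoms: none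
Why: A thermal, concerted, normal-electron-demand [4+2] cycloaddition joins the s-cis diene C10=C5–C6=C7 of 7 to the alkyne of 8 and forms the C9–C10 and C7–C8 bonds in one operation. The closest known reaction type is the Diels–Alder reaction of 2,6,6-trimethyl-1-vinylcyclohexene with acetylenedicarboxylates, the classical entry to drimanes. Ring B is closed by an intermolecular [4+2] annulation onto the preformed ring A, which leaves the C5=C6 and C8=C9 olefins as handles for the later steps. The only new stereocenter, the quaternary C10, is controlled by the C1 pivaloyloxy group, which should sit pseudoaxially to avoid allylic strain with the C10 methyl group and so shield the β face; the dienophile should therefore bond to C10 from the α face and leave the methyl group cis to the C1 oxygen. The step needs π-facial selectivity only, because the symmetrical dienophile removes any regiochemical issue and an alkyne removes endo/exo isomerism.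

**Step 6**
Reactants: 9 dimethyl 1β-(pivaloyloxy)drima-5,8-diene-11,12-dioate
Product: 11 dimethyl 1β-(pivaloyloxy)-9αH-drima-5,7-diene-11,12-dioate, via lithium trienolate 10 (not isolated)
Conditions: LDA, THF, −78 °C; then AcOH, −78 °C
Reagents that add atoms: none
Why: Deprotonation of the doubly allylic C7 methylene gives an extended ester enolate whose kinetic protonation at the α carbon C9 (deconjugative protonation of a dienolate) should occur from the α face opposite the C10 methyl and C1 pivalate groups, setting the 9α-H/9β-ester stereocenter and moving the olefins to the conjugated 5,7-positions.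

**Step 7**
Reactants: 11 dimethyl 1β-(pivaloyloxy)-9αH-drima-5,7-diene-11,12-dioate
Product: 12 dimethyl 5α,6α-epoxy-1β-(pivaloyloxy)-9αH-drim-7-ene-11,12-dioate
Conditions: dimethyldioxirane, acetone, −20 °C
Reagents that add atoms: dimethyldioxirane CC1(C)OO1
Why: The electrophilic dioxirane should epoxidise the electron-richer γ,δ-olefin C5=C6 of the dienoate and not the ester-conjugated C7=C8 olefin, from the α face because the β face is blocked by the axial C10 and C4 methyl groups, which sets the C5 oxygen stereocenter as in 5,6-epoxidations of 5,7-diene steroids.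

**Step 8**
Reactants: 12 dimethyl 5α,6α-epoxy-1β-(pivaloyloxy)-9αH-drim-7-ene-11,12-dioate
Product: 13 dimethyl 5α-hydroxy-1β-(pivaloyloxy)-9αH-drim-7-ene-11,12-dioate
Conditions: Pd2(dba)3·CHCl3 (cat.), n-Bu3P, HCO2H, Et3N, 1,4-dioxane, rt
Reagents that add atoms: none
Why: Zerovalent palladium should ionise the vinyl epoxide with inversion to a π-allyl complex over C6–C8, and hydride from the palladium formate is delivered to the internal carbon C6 (Tsuji–Shimizu hydrogenolysis of alkenyl oxiranes), giving the homoallylic tertiary alcohol with the C5–O bond and its α configuration untouched and the olefin kept in conjugation with the C12 ester.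

**Step 9**
Reactants: 13 dimethyl 5α-hydroxy-1β-(pivaloyloxy)-9αH-drim-7-ene-11,12-dioate
Product: 14 9αH-drim-7-ene-1β,5α,11,12-tetraol
Conditions: LiAlH4, THF, 0 °C to rt
Reagents that add atoms: none
Why: Lithium aluminium hydride reduces the saturated and the α,β-unsaturated ester by 1,2-addition to the primary alcohols and cleaves the pivalate in the same operation, no stereocenter being affected, as in the established reduction of drim-7-ene-11,12-dioates.

**Step 10**
Reactants: 14 9αH-drim-7-ene-1β,5α,11,12-tetraol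
Product: 15 11,12-bis(triethylsilyloxy)-9αH-drim-7-ene-1β,5α-diol
Conditions: TESCl (2.1 equiv), imidazole, CH2Cl2, −20 to 0 °C
Reagents that add atoms: chlorotriethylsilane CC[Si](Cl)(CC)CC
Why: The two primary hydroxyl groups are silylated far faster than the neopentylic secondary C1 hydroxyl and the tertiary C5 hydroxyl, so two equivalents of the silyl chloride should give the bis-ether selectively.

**Step 11**
Reactants: 16 p-coumaric acid
Product: 18 (E)-3-[4-(tert-butyldimethylsilyloxy)phenyl]prop-2-enoic acid, via silyl ester silyl ether 17 (not isolated)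
Conditions: TBSCl (2.3 equiv), imidazole, DMF, rt; then THF/H2O/AcOH, rt
Reagents that add atoms: tert-butyldimethylsilyl chloride CC(C)(C)[Si](C)(C)Cl
Why: Exhaustive silylation followed by mild aqueous acid, which hydrolyses the labile silyl ester but not the aryl silyl ether, should give the phenol-protected acid with the (E) olefin unchanged.

**Step 12**
Reactants: 15 11,12-bis(triethylsilyloxy)-9αH-drim-7-ene-1β,5α-diol; 18 (E)-3-[4-(tert-butyldimethylsilyloxy)phenyl]prop-2-enoic acid
Product: 19 1β-[(E)-4-(tert-butyldimethylsilyloxy)cinnamoyloxy]-11,12-bis(triethylsilyloxy)-9αH-drim-7-en-5α-ol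
Conditions: DCC, DMAP, CH2Cl2, rt to 40 °C
Reagents that add atoms: none
Why: Steglich esterification through the acylpyridinium ion acylates the only reactive hydroxyl group left, the equatorial C1 alcohol, with retention, the tertiary C5 alcohol being inert.

**Step 13**
Reactants: 19 1β-[(E)-4-(tert-butyldimethylsilyloxy)cinnamoyloxy]-11,12-bis(triethylsilyloxy)-9αH-drim-7-en-5α-ol
Product: 20 1β-[(E)-4-(tert-butyldimethylsilyloxy)cinnamoyloxy]-9αH-drim-7-ene-5α,11,12-triol
Conditions: PPTS (cat.), MeOH/CH2Cl2, 0 °C
Reagents that add atoms: none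
Why: Primary triethylsilyl ethers are solvolysed by mild acid in methanol much faster than the aryl tert-butyldimethylsilyl ether or the cinnamate, so selective release of the diol is expected.

**Step 14**
Reactants: 20 1β-[(E)-4-(tert-butyldimethylsilyloxy)cinnamoyloxy]-9αH-drim-7-ene-5α,11,12-triol
Product: 21 1β-[(E)-4-(tert-butyldimethylsilyloxy)cinnamoyloxy]-5α-hydroxy-9αH-drim-7-ene-11,12-dial
Conditions: (COCl)2, DMSO, CH2Cl2, −78 °C; then Et3N, −78 to −20 °C
Reagents that add atoms: none
Why: Swern oxidation converts the allylic and the saturated primary alcohol into the enal and the aldehyde under cold, weakly basic conditions that are known to leave the epimerisable C9 center of drimane dialdehydes intact, the tertiary alcohol being unaffected.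

**Step 15**
Reactants: 21 1β-[(E)-4-(tert-butyldimethylsilyloxy)cinnamoyloxy]-5α-hydroxy-9αH-drim-7-ene-11,12-dial
Product: 22 CNP0323926.1, 1β-[(E)-4-hydroxycinnamoyloxy]-5α-hydroxy-9αH-drim-7-ene-11,12-dial
Conditions: HF·pyridine, THF/pyridine, 0 °C
Reagents that add atoms: none
Why: Buffered hydrogen fluoride cleaves the aryl silyl ether under mildly acidic conditions that should neither epimerise C9 nor cleave the cinnamate.

**Compound list**
1 | 3-ethoxy-2-methylcyclohex-2-en-1-one | CCOC1=C(C)C(=O)CCC1 | starting material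
2 | 3-ethoxy-2,6-dimethylcyclohex-2-en-1-one (racemic, not isolated) | CCOC1=C(C)C(=O)C(C)CC1 | intermediate
3 | 3-ethoxy-2,6,6-trimethylcyclohex-2-en-1-one | CCOC1=C(C)C(=O)C(C)(C)CC1 | intermediate
4 | 3-ethoxy-2,6,6-trimethyl-1-vinylcyclohex-2-en-1-ol (racemic, not isolated) | CCOC1=C(C)C(O)(C=C)C(C)(C)CC1 | intermediate
5 | 2,4,4-trimethyl-3-vinylcyclohex-2-en-1-one | CC1=C(C=C)C(C)(C)CCC1=O | intermediate
6 | (R)-2,4,4-trimethyl-3-vinylcyclohex-2-en-1-ol | O[C@@H]1CCC(C)(C)C(C=C)=C1C | intermediate
7 | (R)-2,4,4-trimethyl-3-vinylcyclohex-2-en-1-yl pivalate | CC(C)(C)C(=O)O[C@@H]1CCC(C)(C)C(C=C)=C1C | intermediate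
8 | dimethyl acetylenedicarboxylate | COC(=O)C#CC(=O)OC | starting material
9 | dimethyl 1β-(pivaloyloxy)drima-5,8-diene-11,12-dioate (10β-methyl) | CC(C)(C)C(=O)O[C@@H]1CCC(C)(C)C2=CCC(C(=O)OC)=C(C(=O)OC)[C@@]12C | intermediate
10 | lithium trienolate of 9 (C7 deprotonated, enolate on the C11 ester, not isolated) | [Li+].CC(C)(C)C(=O)O[C@@H]1CCC(C)(C)C2=CC=C(C(=O)OC)C(=C([O-])OC)[C@@]12C | intermediate
11 | dimethyl 1β-(pivaloyloxy)-9αH-drima-5,7-diene-11,12-dioate | CC(C)(C)C(=O)O[C@@H]1CCC(C)(C)C2=CC=C(C(=O)OC)[C@H](C(=O)OC)[C@@]12C | intermediate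
12 | dimethyl 5α,6α-epoxy-1β-(pivaloyloxy)-9αH-drim-7-ene-11,12-dioate | CC(C)(C)C(=O)O[C@@H]1CCC(C)(C)[C@@]23O[C@H]3C=C(C(=O)OC)[C@H](C(=O)OC)[C@@]12C | intermediate
13 | dimethyl 5α-hydroxy-1β-(pivaloyloxy)-9αH-drim-7-ene-11,12-dioate | CC(C)(C)C(=O)O[C@@H]1CCC(C)(C)[C@]2(O)CC=C(C(=O)OC)[C@H](C(=O)OC)[C@@]12C | intermediate
14 | 9αH-drim-7-ene-1β,5α,11,12-tetraol | O[C@@H]1CCC(C)(C)[C@]2(O)CC=C(CO)[C@H](CO)[C@@]12C | intermediate
15 | 11,12-bis(triethylsilyloxy)-9αH-drim-7-ene-1β,5α-diol | O[C@@H]1CCC(C)(C)[C@]2(O)CC=C(CO[Si](CC)(CC)CC)[C@H](CO[Si](CC)(CC)CC)[C@@]12C | intermediate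
16 | p-coumaric acid, (E)-3-(4-hydroxyphenyl)prop-2-enoic acid | OC(=O)/C=C/c1ccc(O)cc1 | starting material
17 | tert-butyldimethylsilyl (E)-3-[4-(tert-butyldimethylsilyloxy)phenyl]prop-2-enoate (not isolated) | CC(C)(C)[Si](C)(C)OC(=O)/C=C/c1ccc(O[Si](C)(C)C(C)(C)C)cc1 | intermediate
18 | (E)-3-[4-(tert-butyldimethylsilyloxy)phenyl]prop-2-enoic acid | OC(=O)/C=C/c1ccc(O[Si](C)(C)C(C)(C)C)cc1 | intermediate
19 | 1β-[(E)-4-(tert-butyldimethylsilyloxy)cinnamoyloxy]-11,12-bis(triethylsilyloxy)-9αH-drim-7-en-5α-ol | CC(C)(C)[Si](C)(C)Oc1ccc(/C=C/C(=O)O[C@@H]2CCC(C)(C)[C@]3(O)CC=C(CO[Si](CC)(CC)CC)[C@H](CO[Si](CC)(CC)CC)[C@@]23C)cc1 | intermediate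
20 | 1β-[(E)-4-(tert-butyldimethylsilyloxy)cinnamoyloxy]-9αH-drim-7-ene-5α,11,12-triol | CC(C)(C)[Si](C)(C)Oc1ccc(/C=C/C(=O)O[C@@H]2CCC(C)(C)[C@]3(O)CC=C(CO)[C@H](CO)[C@@]23C)cc1 | intermediate
21 | 1β-[(E)-4-(tert-butyldimethylsilyloxy)cinnamoyloxy]-5α-hydroxy-9αH-drim-7-ene-11,12-dial | CC(C)(C)[Si](C)(C)Oc1ccc(/C=C/C(=O)O[C@@H]2CCC(C)(C)[C@]3(O)CC=C(C=O)[C@H](C=O)[C@@]23C)cc1 | intermediate
22 | CNP0323926.1, 1β-[(E)-4-hydroxycinnamoyloxy]-5α-hydroxy-9αH-drim-7-ene-11,12-dial, (1R,5R,9R,10S) | Oc1ccc(/C=C/C(=O)O[C@@H]2CCC(C)(C)[C@]3(O)CC=C(C=O)[C@H](C=O)[C@@]23C)cc1 | target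

**Step count and risks**
Total step count: 15. Longest linear sequence: 14 steps (steps 1 to 10 and 12 to 15).

Steps most likely to fail:

Step 5. The risk is insufficient π-facial discrimination: bonding of the dienophile to C10 syn to the C1 oxygen would give the C10 epimer, which has the wrong absolute configuration at the quaternary center. The hindered diene may also react sluggishly. The fallback sets out from dienol 6 and replaces the acyloxy director by a larger silyloxy group, which also moves the C1 deprotection to a separate fluoride step. Silylation (TIPSOTf, 2,6-lutidine) would give the triisopropylsilyl dienyl ether F1, and cycloaddition with 8 would give the silyloxy adduct F2. Deconjugation through the lithium trienolate F3 would give the 5,7-diene F4, epoxidation would give the epoxide F5, and formate hydrogenolysis would give the hydroxy diester F6. LiAlH4 would then give the silyl-protected triol F7, and TBAF (THF, 50 °C) would come back to the route at tetraol 14.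

Step 8. The risk is misdirected hydride delivery to C8, or β-hydride elimination or rearrangement of the tertiary vinyl epoxide in place of hydrogenolysis. The fallback sets out from adduct 9 and replaces steps 6 to 8 by a radical Markovnikov hydration followed by deconjugation. Mukaiyama hydration (Co(acac)2, PhSiH3, O2, i-PrOH) of the electron-rich C5=C6 olefin should proceed by hydrogen-atom transfer to C6 and trapping of the tertiary C5 radical by oxygen on the open α face, giving the 5α-hydroxy-8-ene diester F8. LDA (2.2 equiv) would convert it into the dilithium alkoxide dienolate F9, and kinetic protonation at C9 would come back to the route at 13.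

Step 12. The risk is slow acylation of the hindered neopentylic C1 hydroxyl group, with N-acylurea formation consuming the acid. The fallback sets out from 15 and builds the cinnamate on the scaffold. Acylation with the small (diethoxyphosphoryl)acetic acid (DCC, DMAP) would give the phosphonoacetate F10. A Masamune–Roush Horner–Wadsworth–Emmons reaction (LiCl, DBU, MeCN) with commercial 4-(tert-butyldimethylsilyloxy)benzaldehyde would form the (E)-olefin and come back to the route at 19.

**Further compounds**
F1 | step 5 | (R)-triisopropyl[(2,4,4-trimethyl-3-vinylcyclohex-2-en-1-yl)oxy]silane | CC(C)[Si](O[C@@H]1CCC(C)(C)C(C=C)=C1C)(C(C)C)C(C)C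
F2 | step 5 | dimethyl 1β-(triisopropylsilyloxy)drima-5,8-diene-11,12-dioate | CC(C)[Si](O[C@@H]1CCC(C)(C)C2=CCC(C(=O)OC)=C(C(=O)OC)[C@@]12C)(C(C)C)C(C)C
F3 | step 5 | lithium trienolate of F2 (not isolated) | [Li+].CC(C)[Si](O[C@@H]1CCC(C)(C)C2=CC=C(C(=O)OC)C(=C([O-])OC)[C@@]12C)(C(C)C)C(C)C
F4 | step 5 | dimethyl 1β-(triisopropylsilyloxy)-9αH-drima-5,7-diene-11,12-dioate | CC(C)[Si](O[C@@H]1CCC(C)(C)C2=CC=C(C(=O)OC)[C@H](C(=O)OC)[C@@]12C)(C(C)C)C(C)C
F5 | step 5 | dimethyl 5α,6α-epoxy-1β-(triisopropylsilyloxy)-9αH-drim-7-ene-11,12-dioate | CC(C)[Si](O[C@@H]1CCC(C)(C)[C@@]23O[C@H]3C=C(C(=O)OC)[C@H](C(=O)OC)[C@@]12C)(C(C)C)C(C)C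
F6 | step 5 | dimethyl 5α-hydroxy-1β-(triisopropylsilyloxy)-9αH-drim-7-ene-11,12-dioate | CC(C)[Si](O[C@@H]1CCC(C)(C)[C@]2(O)CC=C(C(=O)OC)[C@H](C(=O)OC)[C@@]12C)(C(C)C)C(C)C
F7 | step 5 | 1β-(triisopropylsilyloxy)-9αH-drim-7-ene-5α,11,12-triol | CC(C)[Si](O[C@@H]1CCC(C)(C)[C@]2(O)CC=C(CO)[C@H](CO)[C@@]12C)(C(C)C)C(C)C
F8 | step 8 | dimethyl 5α-hydroxy-1β-(pivaloyloxy)drim-8-ene-11,12-dioate | CC(C)(C)C(=O)O[C@@H]1CCC(C)(C)[C@]2(O)CCC(C(=O)OC)=C(C(=O)OC)[C@@]12C
F9 | step 8 | dilithium alkoxide dienolate of F8 (not isolated) | [Li+].[Li+].CC(C)(C)C(=O)O[C@@H]1CCC(C)(C)[C@]2([O-])CC=C(C(=O)OC)C(=C([O-])OC)[C@@]12C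
F10 | step 12 | 1β-[(diethoxyphosphoryl)acetoxy]-11,12-bis(triethylsilyloxy)-9αH-drim-7-en-5α-ol | CCOP(=O)(OCC)CC(=O)O[C@@H]1CCC(C)(C)[C@]2(O)CC=C(CO[Si](CC)(CC)CC)[C@H](CO[Si](CC)(CC)CC)[C@@]12C
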